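**Retrosynthetic overview**

1. The target is 19-acetoxy-20-oxo-ent-labda-8(17),13-dien-16,15-olide. Late disconnections: C20 aldehyde from CH2OH, C19 acetate from the 19,20-diol, butenolide (C13–C16) from CO and a (Z)-13-iodoallylic alcohol, itself from a propargylic alcohol.
2. Enabling feature: in ring B (C5–C6–C7–C8–C9–C10) the exocyclic C8=C17 methylene beside C9–H is the protodesilylated form of a C8=C9 allylsilane, and the quaternary C10 carries the C20 carbonyl. Ring B is therefore the [4+2] adduct of a C7=C8(CH2SiMe3)–C9=C10(CO2Me) diene and the C5=C6 vinyl group on quaternary C4.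
3. Key disconnection: C5–C10 and C6–C7 by a thermal intramolecular Diels–Alder reaction of an acyclic 1,7,9-decatriene. Rings A and B form together in that step; the butenolide ring is closed third.
4. Stereocontrol: only C4 is preset (double Fráter–Seebach alkylation of ethyl (S)-3-hydroxybutanoate). C19 travels as a nitrile, small enough to sit axial in the tether and relay C4 to C5 and C10. C9 is set by protodesilylation.
5. Triene assembly: (R)-bromo nitrile (C1–C6, C18, C19) plus β-keto ester (C9–C15, C20) by C-alkylation, then (Z)-enol triflate, then Negishi coupling with the C7/C8/C17 allylsilane unit.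

Key step: step 11

Assumption: carbons are numbered as in labdane (decalin C1–C10; side chain C11, C12; butenolide C13–C16; C17 on C8; C18 and C19 on C4; C20 on C10), and tert-butyl(3-iodopropoxy)dimethylsilane, 4-chlorobut-2-yn-1-ol and (2-bromoprop-2-en-1-yl)trimethylsilane are taken as catalogue chemicals.

**Route**

Step 1
Reactants: 1 ethyl (S)-3-hydroxybutanoate; 2 tert-butyl(3-iodopropoxy)dimethylsilane
Product: 4 ethyl (2S,3S)-2-[3-(tert-butyldimethylsilyloxy)propyl]-3-hydroxybutanoate, via dilithium dianion 3 (not isolated)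
Conditions: LiN(i-Pr)2 (2.2 equiv), THF, −78 to −20 °C; then 2, DMPU, −20 to 0 °C
Reagents that add atoms: none
Why: Fráter–Seebach alkylation, in which the lithium-chelated dianion should be alkylated at C2 on the face away from the C3 methyl group, giving the 2,3-anti (2S,3S) product.

Step 2
Reactants: 4 ethyl (2S,3S)-2-[3-(tert-butyldimethylsilyloxy)propyl]-3-hydroxybutanoate
Product: 6 ethyl (2R,3S)-2-[3-(tert-butyldimethylsilyloxy)propyl]-3-hydroxy-2-methylbutanoate, via dilithium dianion 5 (not isolated)
Conditions: LiN(i-Pr)2 (2.3 equiv), THF, −78 to −15 °C; then MeI, DMPU, −15 to 0 °C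
Reagents that add atoms: iodomethane, CI
Why: A second Fráter–Seebach alkylation of the re-formed chelated dianion should bring methyl in from the same face as before, so the order of the two alkylations sets the quaternary centre (the later C4) as 2R.

Step 3
Reactants: 6 ethyl (2R,3S)-2-[3-(tert-butyldimethylsilyloxy)propyl]-3-hydroxy-2-methylbutanoate
Product: 7 ethyl (2R)-2-[3-(tert-butyldimethylsilyloxy)propyl]-2-methylbut-3-enoate
Conditions: Burgess reagent (Et3N+SO2N−CO2Me, 2 equiv), toluene, 80 °C
Reagents that add atoms: none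
Why: Burgess dehydration (syn Ei elimination of the sulfamate) can only take a hydrogen from the terminal methyl group because the other neighbour is quaternary, so the vinyl group (the later C5=C6 dienophile) should form with the quaternary centre untouched.

Step 4
Reactants: 7 ethyl (2R)-2-[3-(tert-butyldimethylsilyloxy)propyl]-2-methylbut-3-enoate
Product: 8 (2R)-5-(tert-butyldimethylsilyloxy)-2-ethenyl-2-methylpentanenitrile
Conditions: AlMe3 (3.5 equiv), NH3, then xylene, 130 °C
Reagents that add atoms: dimethylaluminium amide (made in the flask from AlMe3 and NH3), C[Al](C)N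
Why: Aluminium amide aminolysis with dehydration in the same flask is a known ester-to-nitrile conversion and should install the small C19 nitrile without touching the stereocentre, which has no α-hydrogen.

Step 5
Reactants: 8 (2R)-5-(tert-butyldimethylsilyloxy)-2-ethenyl-2-methylpentanenitrile
Product: 9 (2R)-5-bromo-2-ethenyl-2-methylpentanenitrile
Conditions: Ph3PBr2 (1.3 equiv), CH2Cl2, 0 °C to rt
Reagents that add atoms: dibromotriphenylphosphorane, BrP(Br)(c1ccccc1)(c1ccccc1)c1ccccc1
Why: Dibromotriphenylphosphorane converts primary silyl ethers directly into bromides (Appel-type SN2 displacement of an oxyphosphonium ion), which should give the alkylating agent in one operation.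

Step 6
Reactants: 10 4-chlorobut-2-yn-1-ol
Product: 11 (4-chlorobut-2-yn-1-yl)oxy(triethyl)silane
Conditions: Et3SiCl, imidazole, CH2Cl2, 0 °C
Reagents that add atoms: chlorotriethylsilane, CC[Si](Cl)(CC)CC
Why: Standard silylation of the primary propargylic alcohol, the triethylsilyl ether being chosen so that it falls in the acid step 12.

Step 7
Reactants: 12 methyl acetoacetate; 11 (4-chlorobut-2-yn-1-yl)oxy(triethyl)silane
Product: 14 methyl 3-oxo-8-(triethylsilyloxy)oct-6-ynoate, via sodium lithium dianion 13 (not isolated)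
Conditions: NaH, THF, 0 °C; n-BuLi, 0 °C; then 11, 0 °C to rt
Reagents that add atoms: none
Why: Dianion γ-alkylation of an acetoacetate, in which the more basic terminal carbanion should displace the propargylic chloride by SN2 and give the β-keto ester that carries C9–C15 and C20.

Step 8
Reactants: 14 methyl 3-oxo-8-(triethylsilyloxy)oct-6-ynoate; 9 (2R)-5-bromo-2-ethenyl-2-methylpentanenitrile
Product: 15 methyl 2-[(4R)-4-cyano-4-methylhex-5-en-1-yl]-3-oxo-8-(triethylsilyloxy)oct-6-ynoate (both epimers at C2)
Conditions: K2CO3, NaI (0.2 equiv), acetone, 56 °C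
Reagents that add atoms: none
Why: SN2 C-alkylation of the β-keto ester enolate with the primary bromide under Finkelstein catalysis should join C10 to C1, and the new C10 centre is erased in step 9.

Step 9
Reactants: 15 methyl 2-[(4R)-4-cyano-4-methylhex-5-en-1-yl]-3-oxo-8-(triethylsilyloxy)oct-6-ynoate
Product: 17 methyl (2Z)-2-[(4R)-4-cyano-4-methylhex-5-en-1-yl]-8-(triethylsilyloxy)-3-(trifluoromethylsulfonyloxy)oct-2-en-6-ynoate, via sodium enolate 16 (not isolated)
Conditions: NaH, Et2O/toluene, 0 °C; then (CF3SO2)2O, −78 to 0 °C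
Reagents that add atoms: trifluoromethanesulfonic anhydride, O=S(=O)(OS(=O)(=O)C(F)(F)F)C(F)(F)F
Why: O-Triflation of the sodium-chelated enolate in a weakly coordinating medium should give the enol triflate with OTf cis to CO2Me (2Z), the geometry that later places CO2Me on the inside of the diene.

Step 10
Reactants: 17 methyl (2Z)-2-[(4R)-4-cyano-4-methylhex-5-en-1-yl]-8-(triethylsilyloxy)-3-(trifluoromethylsulfonyloxy)oct-2-en-6-ynoate; 18 (2-bromoprop-2-en-1-yl)trimethylsilane
Product: 21 methyl (2Z)-2-[(4R)-4-cyano-4-methylhex-5-en-1-yl]-4-methylidene-3-[5-(triethylsilyloxy)pent-3-yn-1-yl]-5-(trimethylsilyl)pent-2-enoate, via Grignard reagent 19 (not isolated), via organozinc bromide 20 (not isolated)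
Conditions: 18, Mg, THF, reflux; ZnBr2, 0 °C; then 17, Pd(PPh3)4 (5 mol %), THF, 50 °C
Reagents that add atoms: none
Why: Negishi cross-coupling of the alkenylzinc reagent with the enol triflate should proceed with retention of double-bond geometry and give the 2-(silylmethyl)diene without touching ester, nitrile, alkyne or silyl ether.

Step 11
Reactants: 21 methyl (2Z)-2-[(4R)-4-cyano-4-methylhex-5-en-1-yl]-4-methylidene-3-[5-(triethylsilyloxy)pent-3-yn-1-yl]-5-(trimethylsilyl)pent-2-enoate
Product: 22 methyl (4R,5R,10S)-4-cyano-4-methyl-9-[5-(triethylsilyloxy)pent-3-yn-1-yl]-8-[(trimethylsilyl)methyl]-trans-decal-8-ene-10-carboxylate (labdane numbering; nitrile and ester cis-diaxial)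
Conditions: toluene (0.01 M), BHT (0.1 equiv), base-washed sealed tube, 180 °C
Reagents that add atoms: none
Why: Heating the 1,7,9-decatriene should bring the unactivated C5=C6 vinyl group onto the C7=C8–C9=C10 diene in a concerted, suprafacial thermal [4+2] (intramolecular Diels–Alder reaction); the closest known reaction types are thermal cyclisations of unactivated decatrienes to trans-decalins and Diels–Alder reactions of 2-(trimethylsilylmethyl)buta-1,3-dienes, helped here by the ester-lowered diene LUMO and the gem-disubstituted C4. Ring A closes as the six-membered carbocycle of the fused (type 1) mode through a chair-like C1–C2–C3–C4 tether by the C5–C10 bond, and ring B closes as the cyclohexene of the cycloaddition itself (C5–C10 and C6–C7 bonds, new C8=C9 allylsilane). The (2Z) diene geometry puts the tether outside and CO2Me inside, so C10 becomes the quaternary ring-fusion carbon carrying C20, and the anti chair transition state, the only one that keeps the diene off the axial C4 substituent, should give the trans ring fusion with C5–H anti to C20. The configuration at C5 and C10 follows from the preset C4: the linear nitrile, with a much smaller A-value than methyl, takes the axial tether position syn to the incoming C20 ester and methyl the equatorial one, which makes C19 cis to C20. The step needs this facial selectivity together with regio- and chemoselectivity: the four-atom tether allows only the fused regiochemistry, the alkyne hangs on the internal diene carbon C9 and cannot reach the diene, and the inside substituent (CO2Me) has no hydrogen for a competing 1,5-hydrogen shift.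

Step 12
Reactants: 22 methyl (4R,5R,10S)-4-cyano-4-methyl-9-[5-(triethylsilyloxy)pent-3-yn-1-yl]-8-[(trimethylsilyl)methyl]-trans-decal-8-ene-10-carboxylate
Product: 23 methyl (4R,5R,9R,10R)-4-cyano-9-(5-hydroxypent-3-yn-1-yl)-4-methyl-8-methylidene-trans-decalin-10-carboxylate (labdane numbering)
Conditions: CF3CO2H (5 equiv), wet CH2Cl2, 0 °C; NaHCO3 work-up
Reagents that add atoms: none
Why: Protodesilylation of the allylsilane (SE2' protonation at C9 with loss of silicon from C17) should give the exocyclic C8=C17 alkene, with C9 protonated axially on the face opposite the axial C10 ester so that the side chain becomes equatorial (9R), and the wet acid should also cleave the triethylsilyl ether.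

Step 13
Reactants: 23 methyl (4R,5R,9R,10R)-4-cyano-9-(5-hydroxypent-3-yn-1-yl)-4-methyl-8-methylidene-trans-decalin-10-carboxylate
Product: 25 (4R,5S,9R,10R)-19,20-epoxy-16-nor-ent-labd-8(17)-en-13-yne-15,19-diol (19,20-lactol; both configurations at C19), via aluminium aldimine 24 (not isolated)
Conditions: i-Bu2AlH (6 equiv), CH2Cl2, −78 to 0 °C; then 1 M HCl, THF, 0 °C
Reagents that add atoms: water, O
Why: Hydride reduction with i-Bu2AlH should take the nitrile to the aluminium aldimine and the ester to the alcohol, and acid hydrolysis of the aldimine should give the C19 aldehyde, which closes onto the cis-diaxial C20 hydroxyl as the six-membered lactol.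

Step 14
Reactants: 25 (4R,5S,9R,10R)-19,20-epoxy-16-nor-ent-labd-8(17)-en-13-yne-15,19-diol
Product: 27 (4R,5R,9R,10R,13Z)-13-iodo-16-nor-ent-labda-8(17),13-diene-15,19,20-triol, via cyclic vinylalanate 26 (not isolated)
Conditions: NaAlH2(OCH2CH2OMe)2 (Red-Al, 6 equiv), THF, 0 °C to rt; EtOAc; then I2 (1.2 equiv), −78 °C
Reagents that add atoms: iodine, II
Why: Red-Al should reduce the lactol through its open aldehyde form to the 19,20-diol and, in the same flask, add hydride and aluminium trans across the alkyne under direction of the propargylic alkoxide (aluminium on C13), so that iodination with retention should give the (Z)-3-iodoallylic alcohol.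

Step 15
Reactants: 27 (4R,5R,9R,10R,13Z)-13-iodo-16-nor-ent-labda-8(17),13-diene-15,19,20-triol
Product: 28 19,20-dihydroxy-ent-labda-8(17),13-dien-16,15-olide (4R,5R,9R,10R)
Conditions: Pd(PPh3)4 (5 mol %), CO (1 atm), K2CO3, THF, 45 °C
Reagents that add atoms: carbon monoxide, [C-]#[O+]
Why: Palladium-catalysed carbonylative lactonisation, in which oxidative addition of the vinyl iodide to zerovalent palladium, CO insertion and capture of the acylpalladium by the cis allylic hydroxyl should close the α-substituted butenolide with the double bond kept at C13=C14.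

Step 16
Reactants: 28 19,20-dihydroxy-ent-labda-8(17),13-dien-16,15-olide
Product: 29 19-acetoxy-20-hydroxy-ent-labda-8(17),13-dien-16,15-olide (4R,5R,9R,10R)
Conditions: Ac2O (1.05 equiv), 2,4,6-collidine, CH2Cl2, −20 to 0 °C
Reagents that add atoms: acetic anhydride, CC(=O)OC(C)=O
Why: Kinetic acylation should occur at the less hindered C19 hydroxymethyl (on C4, next to a methyl group) in preference to the C20 hydroxymethyl on the ring-fusion carbon, which is axial to both rings and flanked by C1, C9 and the C11 chain.

Step 17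
Reactants: 29 19-acetoxy-20-hydroxy-ent-labda-8(17),13-dien-16,15-olide
Product: 30 19-acetoxy-20-oxo-ent-labda-8(17),13-dien-16,15-olide (4R,5R,9R,10R), the target
Conditions: Dess–Martin periodinane, NaHCO3, CH2Cl2, 0 °C to rt
Reagents that add atoms: none
Why: Dess–Martin oxidation of the neopentyl primary alcohol to the non-enolisable aldehyde should leave acetate, butenolide and exocyclic alkene untouched and, because C19 is already acylated, no lactol can form.

**Compound list**

1 | ethyl (S)-3-hydroxybutanoate | CCOC(=O)C[C@H](C)O | starting material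
2 | tert-butyl(3-iodopropoxy)dimethylsilane | CC(C)(C)[Si](C)(C)OCCCI | starting material
3 | dilithium dianion of 1 (chelated enolate alkoxide) | CCO/C(O[Li])=C/[C@H](C)O[Li] | intermediate
4 | ethyl (2S,3S)-2-[3-(tert-butyldimethylsilyloxy)propyl]-3-hydroxybutanoate | CCOC(=O)[C@@H](CCCO[Si](C)(C)C(C)(C)C)[C@H](C)O | intermediate
5 | dilithium dianion of 4 | CCO/C(O[Li])=C(\CCCO[Si](C)(C)C(C)(C)C)[C@H](C)O[Li] | intermediate
6 | ethyl (2R,3S)-2-[3-(tert-butyldimethylsilyloxy)propyl]-3-hydroxy-2-methylbutanoate | CCOC(=O)[C@](C)(CCCO[Si](C)(C)C(C)(C)C)[C@H](C)O | intermediate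
7 | ethyl (2R)-2-[3-(tert-butyldimethylsilyloxy)propyl]-2-methylbut-3-enoate | CCOC(=O)[C@](C)(CCCO[Si](C)(C)C(C)(C)C)C=C | intermediate
8 | (2R)-5-(tert-butyldimethylsilyloxy)-2-ethenyl-2-methylpentanenitrile | N#C[C@](C)(CCCO[Si](C)(C)C(C)(C)C)C=C | intermediate
9 | (2R)-5-bromo-2-ethenyl-2-methylpentanenitrile | N#C[C@](C)(CCCBr)C=C | intermediate
10 | 4-chlorobut-2-yn-1-ol | OCC#CCCl | starting material
11 | (4-chlorobut-2-yn-1-yl)oxy(triethyl)silane | CC[Si](CC)(CC)OCC#CCCl | intermediate
12 | methyl acetoacetate | COC(=O)CC(C)=O | starting material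
13 | sodium lithium dianion of 12 | COC(=O)C=C([O-])[CH2-].[Na+].[Li+] | intermediate
14 | methyl 3-oxo-8-(triethylsilyloxy)oct-6-ynoate | COC(=O)CC(=O)CCC#CCO[Si](CC)(CC)CC | intermediate
15 | methyl 2-[(4R)-4-cyano-4-methylhex-5-en-1-yl]-3-oxo-8-(triethylsilyloxy)oct-6-ynoate (both epimers at C2) | COC(=O)C(CCC[C@@](C)(C#N)C=C)C(=O)CCC#CCO[Si](CC)(CC)CC | intermediate
16 | sodium (Z)-enolate of 15 | COC(=O)/C(CCC[C@@](C)(C#N)C=C)=C(\[O-])CCC#CCO[Si](CC)(CC)CC.[Na+] | intermediate
17 | methyl (2Z)-2-[(4R)-4-cyano-4-methylhex-5-en-1-yl]-8-(triethylsilyloxy)-3-(trifluoromethylsulfonyloxy)oct-2-en-6-ynoate | COC(=O)/C(CCC[C@@](C)(C#N)C=C)=C(\OS(=O)(=O)C(F)(F)F)CCC#CCO[Si](CC)(CC)CC | intermediate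
18 | (2-bromoprop-2-en-1-yl)trimethylsilane | C=C(Br)C[Si](C)(C)C | starting material
19 | [1-(trimethylsilylmethyl)ethenyl]magnesium bromide | C=C(C[Si](C)(C)C)[Mg]Br | intermediate
20 | [1-(trimethylsilylmethyl)ethenyl]zinc bromide | C=C(C[Si](C)(C)C)[Zn]Br | intermediate
21 | methyl (2Z)-2-[(4R)-4-cyano-4-methylhex-5-en-1-yl]-4-methylidene-3-[5-(triethylsilyloxy)pent-3-yn-1-yl]-5-(trimethylsilyl)pent-2-enoate | COC(=O)/C(CCC[C@@](C)(C#N)C=C)=C(\C(=C)C[Si](C)(C)C)CCC#CCO[Si](CC)(CC)CC | intermediate
22 | methyl (4R,5R,10S)-4-cyano-4-methyl-9-[5-(triethylsilyloxy)pent-3-yn-1-yl]-8-[(trimethylsilyl)methyl]-trans-decal-8-ene-10-carboxylate (labdane numbering; nitrile and ester cis-diaxial) | C[Si](C)(C)CC=1CC[C@@H]2[C@](C)(C#N)CCC[C@@]2(C(=O)OC)C=1CCC#CCO[Si](CC)(CC)CC | intermediate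
23 | methyl (4R,5R,9R,10R)-4-cyano-9-(5-hydroxypent-3-yn-1-yl)-4-methyl-8-methylidene-trans-decalin-10-carboxylate (labdane numbering) | C=C1CC[C@@H]2[C@](C)(C#N)CCC[C@@]2(C(=O)OC)[C@@H]1CCC#CCO | intermediate
24 | aluminium aldimine and alkoxides of 23 after reduction (C19 N-aluminio aldimine, C20 and C15 aluminium alkoxides) | C=C1CC[C@@H]2[C@](C)(C=N[Al](CC(C)C)CC(C)C)CCC[C@@]2(CO[Al](CC(C)C)CC(C)C)[C@@H]1CCC#CCO[Al](CC(C)C)CC(C)C | intermediate
25 | (4R,5S,9R,10R)-19,20-epoxy-16-nor-ent-labd-8(17)-en-13-yne-15,19-diol (19,20-lactol; both configurations at C19) | C=C1CC[C@@H]2[C@](C)(C(O)OC3)CCC[C@@]23[C@@H]1CCC#CCO | intermediate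
26 | cyclic (Z)-vinylalanate of the 19,20-dialkoxide (aluminium on C13 and on O15) | C=C1CC[C@@H]2[C@](C)(C[O-])CCC[C@@]2(C[O-])[C@@H]1CC/C3=C/CO[Al-]3(OCCOC)OCCOC.[Na+].[Na+].[Na+] | intermediate
27 | (4R,5R,9R,10R,13Z)-13-iodo-16-nor-ent-labda-8(17),13-diene-15,19,20-triol | C=C1CC[C@@H]2[C@](C)(CO)CCC[C@@]2(CO)[C@@H]1CC/C(I)=C/CO | intermediate
28 | 19,20-dihydroxy-ent-labda-8(17),13-dien-16,15-olide (4R,5R,9R,10R) | C=C1CC[C@@H]2[C@](C)(CO)CCC[C@@]2(CO)[C@@H]1CCC1=CCOC1=O | intermediate
29 | 19-acetoxy-20-hydroxy-ent-labda-8(17),13-dien-16,15-olide (4R,5R,9R,10R) | C=C1CC[C@@H]2[C@](C)(COC(C)=O)CCC[C@@]2(CO)[C@@H]1CCC1=CCOC1=O | intermediate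
30 | 19-acetoxy-20-oxo-ent-labda-8(17),13-dien-16,15-olide (4R,5R,9R,10R); [(1R,4aR,5R,8aR)-4a-formyl-1-methyl-6-methylidene-5-[2-(2-oxo-2,5-dihydrofuran-3-yl)ethyl]decahydronaphthalen-1-yl]methyl acetate | C=C1CC[C@@H]2[C@](C)(COC(C)=O)CCC[C@@]2(C=O)[C@@H]1CCC1=CCOC1=O | target

**Step count and risks**

Total step count: 17. Longest linear sequence: 15 steps (steps 1–5, then 8–17, from ethyl (S)-3-hydroxybutanoate); steps 6 and 7 form the side branch.

Steps most likely to fail:

Step 11. At the temperature that the unactivated cycloaddition needs, the acid-labile allylsilane diene may be lost by protodesilylation or silyl migration faster than it cyclises, so that the latent C17 methylene never reaches the decalin. The fallback sets out from enol triflate 17. A Stille coupling with tributyl(1-ethoxyvinyl)stannane (Pd(PPh3)4, LiCl, THF, 65 °C) should give the 2-ethoxy diene, the ethoxy triene F1. The same thermal intramolecular Diels–Alder reaction should then give the enol ether cycloadduct F2, which carries no C–Si bond on the ring. Aqueous HCl in THF should hydrolyse the enol ether and the silyl ether and equilibrate C9 to the equatorial side chain, giving the C8 ketone F3. Wittig methylenation (Ph3P=CH2, THF) then comes back to the route at compound 23.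

Step 16. Discrimination between the two neopentyl primary hydroxyls may be insufficient, so that the diacetate and the C20 acetate form beside the wanted C19 acetate. The fallback sets out from diol 28. Iodoetherification (I2, NaHCO3, MeCN, 0 °C) should engage only the C20 hydroxyl, which alone can reach C8 of the exocyclic alkene in a five-membered ring, giving the 8,20-epoxy-17-iodide F4 with the C19 hydroxyl free. Acetylation (Ac2O, pyridine, DMAP) should give the iodoether acetate F5. Reductive elimination with Zn dust in AcOH/EtOH should regenerate the C8=C17 alkene and the C20 hydroxyl and comes back to the route at compound 29.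

Step 4. Conversion of the hindered ester may stall before dehydration is complete, or the silyl ether may be lost under the hot Lewis acidic aluminium amide. The fallback sets out from ester 7. Partial reduction (i-Bu2AlH, 1.1 equiv, CH2Cl2, −78 °C) should give the quaternary aldehyde F6. Oxidative conversion of the aldehyde with I2 in aqueous NH3/THF at rt should give the nitrile and comes back to the route at compound 8.

**Further compounds**

F1 | step 11 | methyl (2Z)-2-[(4R)-4-cyano-4-methylhex-5-en-1-yl]-4-ethoxy-3-[5-(triethylsilyloxy)pent-3-yn-1-yl]penta-2,4-dienoate | COC(=O)/C(CCC[C@@](C)(C#N)C=C)=C(\C(=C)OCC)CCC#CCO[Si](CC)(CC)CC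
F2 | step 11 | methyl (4R,5R,10S)-4-cyano-8-ethoxy-4-methyl-9-[5-(triethylsilyloxy)pent-3-yn-1-yl]-trans-decal-8-ene-10-carboxylate (labdane numbering) | CCOC=1CC[C@@H]2[C@](C)(C#N)CCC[C@@]2(C(=O)OC)C=1CCC#CCO[Si](CC)(CC)CC
F3 | step 11 | methyl (4R,5R,9S,10S)-4-cyano-9-(5-hydroxypent-3-yn-1-yl)-4-methyl-8-oxo-trans-decalin-10-carboxylate (labdane numbering) | O=C1CC[C@@H]2[C@](C)(C#N)CCC[C@@]2(C(=O)OC)[C@@H]1CCC#CCO
F4 | step 16 | 8,20-epoxy-19-hydroxy-17-iodo-ent-labd-13-en-16,15-olide (C4, C5, C9, C10 as in 28) | IC[C@@]13CC[C@@H]2[C@](C)(CO)CCC[C@@]2(CO3)[C@@H]1CCC1=CCOC1=O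
F5 | step 16 | 19-acetoxy-8,20-epoxy-17-iodo-ent-labd-13-en-16,15-olide | IC[C@@]13CC[C@@H]2[C@](C)(COC(C)=O)CCC[C@@]2(CO3)[C@@H]1CCC1=CCOC1=O
F6 | step 4 | (2R)-5-(tert-butyldimethylsilyloxy)-2-ethenyl-2-methylpentanal | O=C[C@](C)(CCCO[Si](C)(C)C(C)(C)C)C=C
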